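**Retrosynthetic overview**

1. Target 16 ⇐ acid hydrolysis of the quinone bis(dimethyl ketal) 15. The side chain is numbered C1′ (ring CH2), C2′ (CHOAc) to C13′.
2. 15 ⇐ C4′–C5′ bond, made in one anodic operation on acetoxy acid 12 and decanoic acid 13: the ring is first oxidised to the bisketal, then a mixed Kolbe coupling expels two CO2.
3. Enabling feature: the C2′ oxygen stands 1,4 to the carbon lost as CO2, so O–C2′–C3′–C4′–CO2H is a ring-opened γ-butyrolactone with the five carbons of D-glutamic acid. The six-membered quinone ring is the two-electron anodic oxidation product of a 1,2,4-trimethoxybenzene ring, which is oxidised about 1 V before a carboxylate.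
4. 12 ⇐ C1′–aryl bond: Cu-catalysed opening of benzyl (R)-4,5-epoxypentanoate 8 (from lactone 5 via tosylate 6) by the Grignard reagent of 1-bromo-2,3,5-trimethoxybenzene 4 (from aldehyde 1).
5. Rings: none is built. The bought γ-lactone ring is traded for an oxirane (step 4) that is opened (step 5); the bought benzene ring becomes the cyclohexadiene bisketal (step 7) and then the quinone (step 8).

Key step: step 7

Remark: the SMILES is read as the (R)-acetate (OAc > ring-CH2 > undecyl > H). Compounds 1, 5 and 13 are taken as commercial; bromide 4 is made in case it cannot be bought.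

**Route**

Step 1
Reactants: 1 3-bromo-4,5-dimethoxybenzaldehyde
Product: 3 3-bromo-4,5-dimethoxyphenol, via 3-bromo-4,5-dimethoxyphenyl formate 2 (not isolated)
Conditions: mCPBA (1.3 equiv), CH2Cl2, rt; then Et3N (cat.), MeOH, rt
Reagents that add atoms: 3-chloroperoxybenzoic acid (mCPBA), OOC(=O)c1cccc(Cl)c1
Why: Baeyer–Villiger (Dakin-type) oxidation in which the electron-rich aryl group (4-OMe para to the formyl group) migrates, followed by base-catalysed methanolysis of the aryl formate.

Step 2
Reactants: 3 3-bromo-4,5-dimethoxyphenol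
Product: 4 1-bromo-2,3,5-trimethoxybenzene
Conditions: MeI (1.5 equiv), K2CO3 (1.5 equiv), acetone, reflux
Reagents that add atoms: iodomethane, CI
Why: Williamson ether synthesis (phenoxide SN2 on iodomethane), which completes the 1,2,4-trioxygenation pattern with bromine at the future C1′ attachment site.

Step 3
Reactants: 5 (R)-5-(hydroxymethyl)dihydrofuran-2(3H)-one
Product: 6 [(2R)-5-oxotetrahydrofuran-2-yl]methyl 4-methylbenzenesulfonate
Conditions: TsCl (1.2 equiv), Et3N (1.5 equiv), DMAP (5 mol %), CH2Cl2, 0 °C
Reagents that add atoms: 4-methylbenzenesulfonyl chloride (TsCl), Cc1ccc(cc1)S(Cl)(=O)=O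
Why: Sulfonylation of the primary alcohol; the stereocentre (chiral pool, D-glutamic acid series) is not touched.

Step 4
Reactants: 6 [(2R)-5-oxotetrahydrofuran-2-yl]methyl 4-methylbenzenesulfonate
Product: 8 benzyl 3-[(2R)-oxiran-2-yl]propanoate (benzyl (R)-4,5-epoxypentanoate), via sodium (2R)-5-(benzyloxy)-5-oxo-1-(tosyloxy)pentan-2-olate 7 (not isolated)
Conditions: BnOH (1.05 equiv), NaH (1.0 equiv), THF, 0 °C; then 6, −20 → 0 °C
Reagents that add atoms: benzyl alcohol (used as sodium benzyloxide), OCc1ccccc1
Why: Alkoxide transesterification opens the lactone and the freed C4 alkoxide closes the oxirane by intramolecular Williamson displacement (3-exo-tet) of the primary tosylate, the reaction type known for methoxide on this lactone tosylate; no bond at the stereocentre is broken, so it stays (R).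

Step 5
Reactants: 4 1-bromo-2,3,5-trimethoxybenzene; 8 benzyl 3-[(2R)-oxiran-2-yl]propanoate
Product: 11 benzyl (4R)-4-acetoxy-5-(2,3,5-trimethoxyphenyl)pentanoate, via (2,3,5-trimethoxyphenyl)magnesium bromide 9 (not isolated), via benzyl (4R)-4-(bromomagnesiooxy)-5-(2,3,5-trimethoxyphenyl)pentanoate 10 (not isolated)
Conditions: 4 (1.3 equiv), Mg, LiCl, THF, 40 °C; CuI (10 mol %), 8, THF, −40 °C; then Ac2O (2.5 equiv), −40 → 0 °C
Reagents that add atoms: acetic anhydride, CC(=O)OC(C)=O
Why: Copper-catalysed Grignard opening of a terminal epoxide at its CH2 carbon (SN2, stereocentre untouched, ester spared at −40 °C), followed by O-acylation of the magnesium alkoxide in the same pot before it can lactonise.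

Step 6
Reactants: 11 benzyl (4R)-4-acetoxy-5-(2,3,5-trimethoxyphenyl)pentanoate
Product: 12 (4R)-4-acetoxy-5-(2,3,5-trimethoxyphenyl)pentanoic acid
Conditions: H2 (1 atm), 10 % Pd/C, EtOAc, rt
Reagents that add atoms: none
Why: Hydrogenolysis of the benzyl ester under neutral conditions, which leaves the secondary acetate, the aryl methyl ethers and the homobenzylic C–O bond intact and avoids the relactonisation that a free γ-hydroxy acid would undergo.

Step 7
Reactants: 12 (4R)-4-acetoxy-5-(2,3,5-trimethoxyphenyl)pentanoic acid; 13 decanoic acid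
Product: 15 (2R)-1-(3,3,5,6,6-pentamethoxycyclohexa-1,4-dien-1-yl)tridecan-2-yl acetate, via (4R)-4-acetoxy-5-(3,3,5,6,6-pentamethoxycyclohexa-1,4-dien-1-yl)pentanoic acid 14 (not isolated)
Conditions: 12 (1 equiv), 13 (8 equiv), sodium decanoate (0.5 equiv, electrolyte), dry MeOH, undivided cell, Pt anode/Pt cathode, 15 °C; +1.25 V vs Ag/AgCl to 2.2 F/mol of 12, then 0.25 A cm−2 to about 1.1 F/mol of total acid (stopped while still acidic); NaHCO3 wash, Et3N-deactivated silica
Reagents that add atoms: methanol, CO
Why: Proposed new method: two established anodic reactions are run back to back in one undivided cell, ordered by potential: near +1.2 V the 2,3,5-trimethoxyphenyl ring of 12 gives its radical cation, which takes up methanol at C2 and C5 (the para-related, methoxy-bearing ring carbons) in an ECEC sequence to form the quinone bis(dimethyl ketal) 14, and only then, at high current density on platinum, the carboxylates of 14 and 13 are discharged, lose CO2, and the primary C4′ radical and the nonyl radical combine at the electrode to make the C4′–C5′ bond. The closest known reaction types are the anodic bisketalisation of 1,4-dimethoxyarenes in methanol and the mixed Kolbe electrolysis of O-acylated hydroxy acids with fatty acids; what is new is their one-pot sequence on an acid that carries the arene, which in a direct Kolbe coupling would be oxidised first and foul the anode, so that the obstacle becomes the event that installs the quinone oxidation level. No ring is closed and no stereocentre is formed; C2′ (set in the chiral pool) lies two carbons from the radical centre, is not part of any radical, cation or enolisable system and therefore keeps its (R) configuration. The step needs arene oxidation before carboxylate oxidation, which the electron-rich trimethoxybenzene ring secures (onset roughly 1 V below that of a carboxylate on platinum), and para-quinone rather than ortho-quinone ketal formation, which the 1,4-relationship of the C2 and C5 methoxy groups secures as in 1,2,4-trimethoxybenzene itself. It also needs radical coupling rather than further oxidation to cations, secured by two unbranched primary radicals without α-heteroatoms, smooth platinum, weakly acidic methanol and high current density, and cross- rather than homo-coupling, secured statistically by the eightfold excess of cheap decanoic acid (its dimer octadecane is removed by chromatography). The decanoate/decanoic acid buffer keeps the solution weakly acidic and water-free, so the acetate should not be methanolysed and the ketals should not be hydrolysed.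

Step 8
Reactants: 15 (2R)-1-(3,3,5,6,6-pentamethoxycyclohexa-1,4-dien-1-yl)tridecan-2-yl acetate
Product: 16 (2R)-1-(5-methoxy-3,6-dioxocyclohexa-1,4-dien-1-yl)tridecan-2-yl acetate (target)
Conditions: 1 M aq HCl/THF (1:3), 0 °C → rt
Reagents that add atoms: water, O
Why: Acid-catalysed hydrolysis of both dimethyl ketals (quinone bisketal → monoketal → quinone) unmasks the 2-methoxy-1,4-benzoquinone, while the vinylogous-ester methoxy group and the secondary acetate should survive dilute acid at room temperature.

**Compound list**

1 | 3-bromo-4,5-dimethoxybenzaldehyde | O=Cc1cc(OC)c(OC)c(Br)c1 | starting material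
2 | 3-bromo-4,5-dimethoxyphenyl formate | O=COc1cc(OC)c(OC)c(Br)c1 | intermediate
3 | 3-bromo-4,5-dimethoxyphenol | Oc1cc(OC)c(OC)c(Br)c1 | intermediate
4 | 1-bromo-2,3,5-trimethoxybenzene | COc1cc(OC)c(OC)c(Br)c1 | intermediate
5 | (R)-5-(hydroxymethyl)dihydrofuran-2(3H)-one | O=C1CC[C@H](CO)O1 | starting material
6 | [(2R)-5-oxotetrahydrofuran-2-yl]methyl 4-methylbenzenesulfonate | Cc1ccc(cc1)S(=O)(=O)OC[C@H]1CCC(=O)O1 | intermediate
7 | sodium (2R)-5-(benzyloxy)-5-oxo-1-(tosyloxy)pentan-2-olate | [Na+].[O-][C@H](CCC(=O)OCc1ccccc1)COS(=O)(=O)c1ccc(C)cc1 | intermediate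
8 | benzyl 3-[(2R)-oxiran-2-yl]propanoate | O=C(OCc1ccccc1)CC[C@@H]1CO1 | intermediate
9 | (2,3,5-trimethoxyphenyl)magnesium bromide | COc1cc(OC)c(OC)c([Mg]Br)c1 | intermediate
10 | benzyl (4R)-4-(bromomagnesiooxy)-5-(2,3,5-trimethoxyphenyl)pentanoate | O=C(OCc1ccccc1)CC[C@H](Cc1cc(OC)cc(OC)c1OC)O[Mg]Br | intermediate
11 | benzyl (4R)-4-acetoxy-5-(2,3,5-trimethoxyphenyl)pentanoate | O=C(OCc1ccccc1)CC[C@H](Cc1cc(OC)cc(OC)c1OC)OC(C)=O | intermediate
12 | (4R)-4-acetoxy-5-(2,3,5-trimethoxyphenyl)pentanoic acid | OC(=O)CC[C@H](Cc1cc(OC)cc(OC)c1OC)OC(C)=O | intermediate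
13 | decanoic acid | CCCCCCCCCC(O)=O | starting material
14 | (4R)-4-acetoxy-5-(3,3,5,6,6-pentamethoxycyclohexa-1,4-dien-1-yl)pentanoic acid | OC(=O)CC[C@H](CC1=CC(OC)(OC)C=C(OC)C1(OC)OC)OC(C)=O | intermediate
15 | (2R)-1-(3,3,5,6,6-pentamethoxycyclohexa-1,4-dien-1-yl)tridecan-2-yl acetate | CCCCCCCCCCC[C@H](CC1=CC(OC)(OC)C=C(OC)C1(OC)OC)OC(C)=O | intermediate
16 | (2R)-1-(5-methoxy-3,6-dioxocyclohexa-1,4-dien-1-yl)tridecan-2-yl acetate | CCCCCCCCCCC[C@H](CC1=CC(=O)C=C(OC)C1=O)OC(C)=O | target

**Step count**

Total steps: 8. Longest linear sequence: 6 (steps 3–8 from 5, or steps 1, 2, 5–8 from 1).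

**Steps most likely to fail**

Step 7 (bears the label "Proposed new method"). Three processes may go wrong. Once the arene is consumed and the anode potential rises, the enol-ether double bond of the ring ketal may be oxidised further. Arene-derived films may passivate the platinum, so that the carboxylate layer needed for radical coupling never forms. The C4′ radical may be lost to two-electron (Hofer–Moest) products, to disproportionation, or to addition to the ring diene. The fallback uses known chemistry, sets out from 12 and comes back at 16. Acid 12 is converted (N-hydroxyphthalimide, DIC, DMAP cat., CH2Cl2) into the redox-active ester 1,3-dioxoisoindolin-2-yl (4R)-4-acetoxy-5-(2,3,5-trimethoxyphenyl)pentanoate F1, and decanoic acid 13 in the same way into 1,3-dioxoisoindolin-2-yl decanoate F2. F1 and F2 (3 equiv) are joined at the same C4′–C5′ bond by the nickel-electrocatalytic doubly decarboxylative C(sp3)–C(sp3) coupling of two such esters (NiCl2·6H2O, terpyridine-type ligand, AgNO3, Mg sacrificial anode, RVC cathode, NMP, rt). This is a reductive process in which the trimethoxyarene and the acetate are inert, and it should give (2R)-1-(2,3,5-trimethoxyphenyl)tridecan-2-yl acetate F3. Oxidative demethylation of F3 with ceric ammonium nitrate (MeCN/H2O, 0 °C) at the para-related C2/C5 methoxy groups then gives the quinone 16 directly.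

Step 5. The magnesium alkoxide 10 may close onto the benzyl ester (loss of benzyl alcohol, lactone formation) before it is acylated, so that a mixture results. The fallback sets out from 4 and 8 and comes back at 11. The copper-catalysed opening is run without acylation and quenched with aqueous NH4Cl. The resulting mixture of benzyl (4R)-4-hydroxy-5-(2,3,5-trimethoxyphenyl)pentanoate F6 and lactone is driven completely to (5R)-5-(2,3,5-trimethoxybenzyl)dihydrofuran-2(3H)-one F4 (TsOH cat., toluene, rt). F4 is saponified (KOH, MeOH/H2O, then evaporation) to potassium (4R)-4-hydroxy-5-(2,3,5-trimethoxyphenyl)pentanoate F5. F5 is alkylated at the carboxylate (BnBr, DMF, rt) to give F6 under non-acidic conditions, and F6 is acetylated at once (Ac2O, Et3N, DMAP, CH2Cl2, 0 °C) to 11.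

Step 4. Benzyloxide may displace the tosylate directly or open the newly formed oxirane, and ester exchange between opened molecules may give oligomers. The fallback leaves the lactone series, sets out from 4 (as its Grignard reagent 9) and comes back at 12.
- Reagent 9 opens commercial (S)-epichlorohydrin at the oxirane CH2 (CuI cat., THF, −40 °C) to give (2S)-1-chloro-3-(2,3,5-trimethoxyphenyl)propan-2-ol F7.
- NaOH in MeOH closes F7 to (2S)-2-(2,3,5-trimethoxybenzyl)oxirane F8.
- The lithium enolate of tert-butyl acetate F9 (LDA, THF, −78 °C), activated with Et2AlCl, opens F8 at the terminal carbon to tert-butyl (4R)-4-hydroxy-5-(2,3,5-trimethoxyphenyl)pentanoate F10. The descriptor changes from S to R only because the CIP order of the two CH2 groups changes; no bond at the stereocentre is broken.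
- Ac2O, Et3N and DMAP give tert-butyl (4R)-4-acetoxy-5-(2,3,5-trimethoxyphenyl)pentanoate F11.
- TFA with Et3SiH as cation scavenger (CH2Cl2, 0 °C) removes the tert-butyl group to give 12.

**Further compounds**

F1 | step 7 | 1,3-dioxoisoindolin-2-yl (4R)-4-acetoxy-5-(2,3,5-trimethoxyphenyl)pentanoate | O=C(ON1C(=O)c2ccccc2C1=O)CC[C@H](Cc1cc(OC)cc(OC)c1OC)OC(C)=O
F2 | step 7 | 1,3-dioxoisoindolin-2-yl decanoate | CCCCCCCCCC(=O)ON1C(=O)c2ccccc2C1=O
F3 | step 7 | (2R)-1-(2,3,5-trimethoxyphenyl)tridecan-2-yl acetate | CCCCCCCCCCC[C@H](Cc1cc(OC)cc(OC)c1OC)OC(C)=O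
F4 | step 5 | (5R)-5-(2,3,5-trimethoxybenzyl)dihydrofuran-2(3H)-one | O=C1CC[C@H](Cc2cc(OC)cc(OC)c2OC)O1
F5 | step 5 | potassium (4R)-4-hydroxy-5-(2,3,5-trimethoxyphenyl)pentanoate | [K+].[O-]C(=O)CC[C@H](Cc1cc(OC)cc(OC)c1OC)O
F6 | step 5 | benzyl (4R)-4-hydroxy-5-(2,3,5-trimethoxyphenyl)pentanoate | O=C(OCc1ccccc1)CC[C@H](Cc1cc(OC)cc(OC)c1OC)O
F7 | step 4 | (2S)-1-chloro-3-(2,3,5-trimethoxyphenyl)propan-2-ol | ClC[C@@H](O)Cc1cc(OC)cc(OC)c1OC
F8 | step 4 | (2S)-2-(2,3,5-trimethoxybenzyl)oxirane | C1[C@@H](O1)Cc2cc(OC)cc(OC)c2OC
F9 | step 4 | lithium enolate of tert-butyl acetate | [Li+].[O-]C(=C)OC(C)(C)C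
F10 | step 4 | tert-butyl (4R)-4-hydroxy-5-(2,3,5-trimethoxyphenyl)pentanoate | CC(C)(C)OC(=O)CC[C@@H](O)Cc1cc(OC)cc(OC)c1OC
F11 | step 4 | tert-butyl (4R)-4-acetoxy-5-(2,3,5-trimethoxyphenyl)pentanoate | CC(C)(C)OC(=O)CC[C@H](Cc1cc(OC)cc(OC)c1OC)OC(C)=O
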